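**Retrosynthetic overview**

1. The target is reached by acylation of the C6 hydroxyl of a trans-4,5-epoxy-6-ol with silyl-protected vanillic acid and final desilylation; the oxirane comes from chelation-controlled MeMgBr addition to a C4 ketone, followed by displacement of a C5 sulfonate by the new C4 alkoxide.
2. The ten-membered carbocycle (C4 ketone, E-C1=C10) comes from a 12-membered β-keto allylic macrolactone by Pd-catalysed decarboxylative ring contraction: the C2–C3 bond forms and the two lactone atoms C(=O)–O leave as CO2.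
3. Enabling feature: in the ten-membered ring C4 (oxirane carbon, a ketone before methylation) is γ,δ to the C1=C10 alkene (C4–C3–C2–C1=C10), so C3 is a latent enolate carbon and C2 a latent allyl terminus; a carboxyl on C3 esterified to O–C2 ties them into an unstrained 12-membered ring.
4. The macrolactone comes from acylketene lactonisation of a hydroxy β-keto ester; the chain comes from Roskamp homologation, Zr-catalysed carboalumination, chelation-controlled propargylation and a syn-aldol of an isovaleryl imide with an L-tartrate-derived α-alkoxy aldehyde (sets C5–C8).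
5. Ring order: 12-membered lactone, then ten-membered carbocycle, then oxirane.

Key step: step 15

Remark: locants C1–C10 are those of the ten-membered ring of the target (C4/C5 oxirane carbons, C6 ester carbon, C7 isopropyl carbon, C8 carbinol carbon, C1=C10 alkene); palladium intermediates are written without phosphine ligands. PMB = 4-methoxybenzyl, NAP = 2-naphthylmethyl, TBS = tert-butyldimethylsilyl.

**Route**

Step 1
Reactants: 1 diethyl L-tartrate
Product: 2 diethyl (4R,5R)-2-(4-methoxyphenyl)-1,3-dioxolane-4,5-dicarboxylate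
Conditions: 4-MeOC6H4CH(OMe)2, TsOH (cat.), toluene, 80 °C
Reagents that add atoms: p-anisaldehyde dimethyl acetal, COC(OC)c1ccc(OC)cc1
Why: Acid-catalysed transacetalisation of the 1,2-diol; the C2 symmetry gives a single acetal and the stereocentres are not touched.

Step 2
Reactants: 2 diethyl (4R,5R)-2-(4-methoxyphenyl)-1,3-dioxolane-4,5-dicarboxylate
Product: 3 2-O-(4-methoxybenzyl)-L-threitol
Conditions: DIBAL-H (excess), CH2Cl2, −78 → 0 °C; Rochelle salt
Reagents that add atoms: none
Why: DIBAL reduces both esters and then opens the p-methoxybenzylidene acetal reductively; by symmetry either C–O cleavage gives the same mono-PMB ether.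

Step 3
Reactants: 3 2-O-(4-methoxybenzyl)-L-threitol
Product: 4 2-O-(4-methoxybenzyl)-3,4-O-isopropylidene-L-threitol
Conditions: Me2C(OMe)2, PPTS (cat.), acetone, rt
Reagents that add atoms: 2,2-dimethoxypropane, COC(C)(C)OC
Why: Acetonide formation should favour the five-membered dioxolane on the terminal 1,2-diol over the 1,3-dioxane, leaving the primary C1 hydroxyl free.

Step 4
Reactants: 4 2-O-(4-methoxybenzyl)-3,4-O-isopropylidene-L-threitol
Product: 5 2-O-(4-methoxybenzyl)-3,4-O-isopropylidene-L-threose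
Conditions: Dess–Martin periodinane, NaHCO3, CH2Cl2, 0 °C → rt; used crude
Reagents that add atoms: none
Why: Buffered Dess–Martin oxidation of the primary alcohol should give the α-alkoxy aldehyde without epimerisation if used directly.

Step 5
Reactants: 6 (S)-4-benzyl-3-(3-methylbutanoyl)oxazolidin-2-one; 5 2-O-(4-methoxybenzyl)-3,4-O-isopropylidene-L-threose
Product: 8 syn-aldol adduct (5S,6S,7S; C6–OH), via Z-boron enolate 7 (not isolated)
Conditions: n-Bu2BOTf, i-Pr2NEt, CH2Cl2, −78 → 0 °C; then 5, −78 → 0 °C; pH 7 buffer/MeOH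
Reagents that add atoms: dibutylboron triflate, CCCCB(CCCC)OS(=O)(=O)C(F)(F)F (boron is held only in intermediate 7)
Why: Evans syn-aldol through a Zimmerman–Traxler chair; the auxiliary sets C6 and C7 (syn), and the Cornforth preference of the α-alkoxy aldehyde toward a Z-enolate (new OH anti to C5–OPMB) is matched with it.

Step 6
Reactants: 8 syn-aldol adduct
Product: 9 C6 O-(2-naphthylmethyl) ether of 8
Conditions: 2-naphthylmethyl trichloroacetimidate, TfOH (cat.), CH2Cl2–cyclohexane, 0 °C
Reagents that add atoms: 2-naphthylmethyl 2,2,2-trichloroacetimidate, N=C(OCc1ccc2ccccc2c1)C(Cl)(Cl)Cl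
Why: Acid-catalysed imidate alkylation protects the aldol hydroxyl without base, so retro-aldol cleavage is avoided; NAP is a chelating ether orthogonal to PMB.

Step 7
Reactants: 9 C6 O-(2-naphthylmethyl) ether
Product: 10 primary alcohol (C8H2OH; C5–OPMB, C6–ONAP, C7-isopropyl, terminal acetonide)
Conditions: LiBH4, MeOH (1 equiv), THF, 0 °C
Reagents that add atoms: none
Why: Reductive removal of the oxazolidinone auxiliary by hydride attack on the exocyclic imide carbonyl; the C7 stereocentre is not enolised.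

Step 8
Reactants: 10 primary alcohol
Product: 11 aldehyde (C8HO; α-isopropyl, β-ONAP)
Conditions: Dess–Martin periodinane, NaHCO3, CH2Cl2, 0 °C → rt; used crude
Reagents that add atoms: none
Why: Mild buffered oxidation to the α-branched aldehyde, which should keep its C7 configuration if used at once.

Step 9
Reactants: 11 aldehyde
Product: 12 homopropargylic alcohol (C8–OH anti to C7-isopropyl and anti to C6–ONAP)
Conditions: allenyltributylstannane, MgBr2·OEt2, CH2Cl2, −20 °C
Reagents that add atoms: allenyltributylstannane, C=C=C[Sn](CCCC)(CCCC)CCCC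
Why: SE2′ propargylation of the six-membered magnesium chelate between the aldehyde oxygen and C6–ONAP (Cram-chelate control); attack anti to the C7 isopropyl group sets C8, and α- and β-induction reinforce.

Step 10
Reactants: 12 homopropargylic alcohol
Product: 13 C8 TBS ether
Conditions: TBSOTf, 2,6-lutidine, CH2Cl2, −78 → 0 °C
Reagents that add atoms: tert-butyldimethylsilyl triflate, CC(C)(C)[Si](C)(C)OS(=O)(=O)C(F)(F)F
Why: Silylation of the hindered secondary alcohol with the triflate at low temperature, where the acetonide should survive.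

Step 11
Reactants: 13 C8 TBS ether
Product: 15 (E)-allylic alcohol (C10 methyl, C2H2OH), via alkenylalane 14 (not isolated)
Conditions: Me3Al, Cp2ZrCl2 (cat.), H2O (1 equiv), CH2Cl2, −20 °C; n-BuLi, −78 °C; (CH2O)n, THF, rt
Reagents that add atoms: trimethylaluminium, C[Al](C)C; paraformaldehyde (as formaldehyde), C=O
Why: Negishi Zr-catalysed syn-carboalumination puts methyl on the internal and aluminium on the terminal alkyne carbon, and hydroxymethylation of the alanate with retention gives the E-trisubstituted allylic alcohol.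

Step 12
Reactants: 15 (E)-allylic alcohol
Product: 17 α-alkoxy aldehyde (C4HO), via vicinal diol 16 (not isolated)
Conditions: H5IO6, EtOAc, 0 °C → rt
Reagents that add atoms: none
Why: Periodic acid hydrolyses the terminal acetonide and cleaves the resulting glycol in one pot under non-basic conditions; no other 1,2-diol is present and the free allylic alcohol is inert.

Step 13
Reactants: 17 α-alkoxy aldehyde
Product: 18 tert-butyl β-keto ester (C3H2, C4 ketone)
Conditions: tert-butyl diazoacetate, SnCl2 (cat.), CH2Cl2, rt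
Reagents that add atoms: tert-butyl diazoacetate, CC(C)(C)OC(=O)C=[N+]=[N-]
Why: Roskamp reaction (Lewis-acid-promoted diazo ester addition, 1,2-hydride shift, loss of N2) turns the aldehyde carbon into the C4 ketone without basic enolisation of C5.

Step 14
Reactants: 18 tert-butyl β-keto ester
Product: 20 12-membered β-keto macrolactone, via acylketene 19 (not isolated)
Conditions: toluene, 110 °C, 1 mM, slow addition
Reagents that add atoms: none
Why: Thermal loss of tert-butanol from the tert-butyl β-keto ester gives an acylketene that the primary allylic C2 hydroxyl should trap intramolecularly (acylketene macrolactonisation) to an unstrained 12-membered ring.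

Step 15
Reactants: 20 12-membered β-keto macrolactone
Product: 23 ten-membered ketone (5S,6S,7S,8R,1(10)E; 4-oxo, 5-OPMB, 6-ONAP, 7-isopropyl, 8-OTBS), via allylpalladium carboxylate 21 (not isolated), via palladium enolate 22 (not isolated)
Conditions: Pd(PPh3)4 (10 mol %), toluene, 2 mM, 40 °C
Reagents that add atoms: tetrakis(triphenylphosphine)palladium(0), [Pd].c1ccc(cc1)P(c1ccccc1)c1ccccc1.c1ccc(cc1)P(c1ccccc1)c1ccccc1.c1ccc(cc1)P(c1ccccc1)c1ccccc1.c1ccc(cc1)P(c1ccccc1)c1ccccc1 (palladium is held only in intermediates 21 and 22)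
Why: Proposed new method: Pd(0) ionises the allylic C2–O bond of the lactone to the allylpalladium β-keto carboxylate 21, which stays tethered through C4–C10; loss of CO2 gives the palladium enolate 22 of the C4 ketone regiospecifically at C3, and C3–C2 bond formation releases Pd(0) and the ten-membered ketone, so the ring contracts by the two lactone atoms C(=O)–O. The closest known reactions are the Tsuji–Saegusa decarboxylative allylation (palladium Carroll reaction) of acyclic allyl β-keto esters and the palladium-catalysed isomerisation of vinyl lactones to carbocyclic acids, neither of which has been shown on a macrocyclic β-keto lactone. The ten-membered ring closes by C-allylation of the enolate carbon at the primary allyl terminus C2 (endo mode, alkene inside the new ring); attack at the tertiary terminus C10 (exo mode) would give a more strained eight-membered ring with a quaternary carbon and is also disfavoured in intermolecular cases. No stereocentre is formed: C5–C8 are not touched under the neutral conditions, and the E geometry of C1=C10 should be kept because syn–anti exchange of the allyl unit would need η1-bonding at tertiary C10. The step needs C- over O-allylation, C3 rather than C5 as the nucleophilic carbon, and ring closure rather than oligomerisation or diene formation by β-hydride loss; decarboxylative generation of the enolate at C3 only, a contact ion pair in a weakly polar solvent and high dilution should secure these.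

Step 16
Reactants: 23 ten-membered ketone
Product: 24 tertiary alcohol (4R; C4 methyl, C4–OH anti to C5–OPMB)
Conditions: MeMgBr, CH2Cl2–Et2O, −78 °C
Reagents that add atoms: methylmagnesium bromide, C[Mg]Br
Why: Cram-chelate addition to the α-alkoxy ketone: magnesium bridges the C4 carbonyl and C5–OPMB, and methyl enters from the H5 side, which is also the outer face of the ring, setting C4.

Step 17
Reactants: 24 tertiary alcohol
Product: 25 4,5-diol (C5–OH free, C6–ONAP kept)
Conditions: (NH4)2Ce(NO3)6, MeCN–H2O, NaHCO3, 0 °C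
Reagents that add atoms: none
Why: Oxidative cleavage of the more electron-rich PMB ether by ceric ammonium nitrate, a reagent known to spare 2-naphthylmethyl ethers.

Step 18
Reactants: 25 4,5-diol
Product: 27 trans-4,5-epoxide (4R,5R; C6–ONAP, C8–OTBS), via C5 mesylate 26 (not isolated)
Conditions: MsCl, Et3N, CH2Cl2, −20 °C; then K2CO3, MeOH, rt
Reagents that add atoms: methanesulfonyl chloride, CS(=O)(=O)Cl (its atoms are held only in intermediate 26)
Why: Only the secondary C5 hydroxyl is sulfonylated; the C4 alkoxide then displaces it anti-periplanar (intramolecular Williamson, 3-exo-tet) with inversion at C5, giving the trans oxirane with C3 and C6 on opposite sides.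

Step 19
Reactants: 27 trans-4,5-epoxide
Product: 28 epoxy alcohol (C6–OH free)
Conditions: DDQ, CH2Cl2–pH 7 buffer, rt
Reagents that add atoms: none
Why: Oxidative removal of the NAP ether under buffered neutral conditions, which should spare the oxirane, the silyl ether and the trisubstituted alkene.

Step 20
Reactants: 29 vanillic acid
Product: 31 4-(tert-butyldimethylsilyloxy)-3-methoxybenzoic acid, via bis-silyl derivative 30 (not isolated)
Conditions: TBSCl (2.2 equiv), imidazole, DMF, rt; then AcOH–THF–H2O, rt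
Reagents that add atoms: tert-butyldimethylsilyl chloride, CC(C)(C)[Si](C)(C)Cl
Why: Both acidic OH groups are silylated, and the much more labile silyl ester is then hydrolysed selectively, leaving the aryl silyl ether.

Step 21
Reactants: 28 epoxy alcohol; 31 4-(tert-butyldimethylsilyloxy)-3-methoxybenzoic acid
Product: 33 bis-TBS-protected target, via mixed anhydride 32 (not isolated)
Conditions: 2,4,6-Cl3C6H2COCl, Et3N, toluene, rt; then 28, DMAP, 40 °C
Reagents that add atoms: 2,4,6-trichlorobenzoyl chloride, O=C(Cl)c1c(Cl)cc(Cl)cc1Cl (its atoms are held only in intermediate 32)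
Why: Yamaguchi esterification: DMAP attacks the less hindered aroyl carbonyl of the mixed anhydride and the acylpyridinium acylates the hindered secondary C6 hydroxyl under basic conditions that the oxirane tolerates.

Step 22
Reactants: 33 bis-TBS-protected target
Product: 34 target (4R,5R,6S,7R,8R,1(10)E)
Conditions: TBAF, AcOH (1:1), THF, 0 → 40 °C
Reagents that add atoms: none
Why: Buffered fluoride removes the aryl and the secondary silyl ether in one operation; buffering should suppress 1,3-acyl migration and acid-induced transannular opening of the epoxide.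

**Compound list**

1 | diethyl L-tartrate (2R,3R) | CCOC(=O)[C@H](O)[C@@H](O)C(=O)OCC | starting material
2 | diethyl (4R,5R)-2-(4-methoxyphenyl)-1,3-dioxolane-4,5-dicarboxylate | CCOC(=O)[C@@H]1OC(c2ccc(OC)cc2)O[C@H]1C(=O)OCC | intermediate
3 | 2-O-(4-methoxybenzyl)-L-threitol | OC[C@H](OCc1ccc(OC)cc1)[C@@H](O)CO | intermediate
4 | 2-O-(4-methoxybenzyl)-3,4-O-isopropylidene-L-threitol | OC[C@H](OCc1ccc(OC)cc1)[C@@H]1COC(C)(C)O1 | intermediate
5 | 2-O-(4-methoxybenzyl)-3,4-O-isopropylidene-L-threose, (2R)-2-[(4S)-2,2-dimethyl-1,3-dioxolan-4-yl]-2-(4-methoxybenzyloxy)acetaldehyde | O=C[C@H](OCc1ccc(OC)cc1)[C@@H]1COC(C)(C)O1 | intermediate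
6 | (S)-4-benzyl-3-(3-methylbutanoyl)oxazolidin-2-one | CC(C)CC(=O)N1C(=O)OC[C@@H]1Cc1ccccc1 | starting material
7 | Z-dibutylboron enolate of 6 | CC(C)/C=C(\OB(CCCC)CCCC)N1C(=O)OC[C@@H]1Cc1ccccc1 | intermediate
8 | (4S)-4-benzyl-3-[(2S,3S,4S)-4-[(4S)-2,2-dimethyl-1,3-dioxolan-4-yl]-3-hydroxy-4-(4-methoxybenzyloxy)-2-isopropylbutanoyl]oxazolidin-2-one (syn-aldol adduct) | CC1(C)OC[C@H](O1)[C@@H](OCc2ccc(OC)cc2)[C@@H](O)[C@H](C(C)C)C(=O)N3C(=O)OC[C@@H]3Cc4ccccc4 | intermediate
9 | 3-O-(2-naphthylmethyl) ether of 8 (C6–ONAP) | CC1(C)OC[C@H](O1)[C@@H](OCc2ccc(OC)cc2)[C@@H](OCc3ccc4ccccc4c3)[C@H](C(C)C)C(=O)N5C(=O)OC[C@@H]5Cc6ccccc6 | intermediate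
10 | primary alcohol from 9 (C8H2OH; configuration at C5, C6, C7 and the dioxolane unchanged) | CC1(C)OC[C@H](O1)[C@@H](OCc2ccc(OC)cc2)[C@@H](OCc3ccc4ccccc4c3)[C@H](C(C)C)CO | intermediate
11 | aldehyde from 10 (C8HO) | CC1(C)OC[C@H](O1)[C@@H](OCc2ccc(OC)cc2)[C@@H](OCc3ccc4ccccc4c3)[C@H](C(C)C)C=O | intermediate
12 | homopropargylic alcohol (C8–OH, 7,8-anti, 6,8-anti; terminal alkyne) | CC1(C)OC[C@H](O1)[C@@H](OCc2ccc(OC)cc2)[C@@H](OCc3ccc4ccccc4c3)[C@H](C(C)C)[C@H](O)CC#C | intermediate
13 | C8 TBS ether of 12 | CC1(C)OC[C@H](O1)[C@@H](OCc2ccc(OC)cc2)[C@@H](OCc3ccc4ccccc4c3)[C@H](C(C)C)[C@H](O[Si](C)(C)C(C)(C)C)CC#C | intermediate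
14 | (E)-alkenyl(dimethyl)alane from 13 | CC1(C)OC[C@H](O1)[C@@H](OCc2ccc(OC)cc2)[C@@H](OCc3ccc4ccccc4c3)[C@H](C(C)C)[C@H](O[Si](C)(C)C(C)(C)C)C/C(C)=C/[Al](C)C | intermediate
15 | (E)-allylic alcohol (C2H2OH, C10 methyl, E-C1=C10; terminal acetonide) | CC1(C)OC[C@H](O1)[C@@H](OCc2ccc(OC)cc2)[C@@H](OCc3ccc4ccccc4c3)[C@H](C(C)C)[C@H](O[Si](C)(C)C(C)(C)C)C/C(C)=C/CO | intermediate
16 | vicinal diol from 15 (acetonide removed) | OC[C@H](O)[C@@H](OCc1ccc(OC)cc1)[C@@H](OCc2ccc3ccccc3c2)[C@H](C(C)C)[C@H](O[Si](C)(C)C(C)(C)C)C/C(C)=C/CO | intermediate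
17 | α-alkoxy aldehyde (C4HO; 5S-OPMB, 6S-ONAP, 7S-isopropyl, 8R-OTBS, C2H2OH) | O=C[C@@H](OCc1ccc(OC)cc1)[C@@H](OCc2ccc3ccccc3c2)[C@H](C(C)C)[C@H](O[Si](C)(C)C(C)(C)C)C/C(C)=C/CO | intermediate
18 | tert-butyl β-keto ester (C3H2 between ester and C4 ketone) | CC(C)(C)OC(=O)CC(=O)[C@@H](OCc1ccc(OC)cc1)[C@@H](OCc2ccc3ccccc3c2)[C@H](C(C)C)[C@H](O[Si](C)(C)C(C)(C)C)C/C(C)=C/CO | intermediate
19 | acylketene from 18 | O=C=CC(=O)[C@@H](OCc1ccc(OC)cc1)[C@@H](OCc2ccc3ccccc3c2)[C@H](C(C)C)[C@H](O[Si](C)(C)C(C)(C)C)C/C(C)=C/CO | intermediate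
20 | 12-membered β-keto macrolactone (ring: lactone C(=O), C3, C4, C5, C6, C7, C8, C9, C10, C1, C2, O) | O=C1CC(=O)[C@@H](OCc2ccc(OC)cc2)[C@@H](OCc3ccc4ccccc4c3)[C@H](C(C)C)[C@H](O[Si](C)(C)C(C)(C)C)C/C(C)=C/CO1 | intermediate
21 | allylpalladium(II) β-keto carboxylate (σ-allyl form, ligands omitted) | O=C1CC(=O)[C@@H](OCc2ccc(OC)cc2)[C@@H](OCc3ccc4ccccc4c3)[C@H](C(C)C)[C@H](O[Si](C)(C)C(C)(C)C)C/C(C)=C/C[Pd]O1 | intermediate
22 | O-bound palladium(II) enolate of the C4 ketone with σ-allyl at C2 (ligands omitted) | C=C1[C@@H](OCc2ccc(OC)cc2)[C@@H](OCc3ccc4ccccc4c3)[C@H](C(C)C)[C@H](O[Si](C)(C)C(C)(C)C)C/C(C)=C/C[Pd]O1 | intermediate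
23 | ten-membered ketone (5S,6S,7S,8R,1(10)E)-5-(4-methoxybenzyloxy)-6-(2-naphthylmethoxy)-7-isopropyl-8-(tert-butyldimethylsilyloxy)-10-methylcyclodec-1(10)-en-4-one (ring locants of the target) | O=C1[C@@H](OCc2ccc(OC)cc2)[C@@H](OCc3ccc4ccccc4c3)[C@H](C(C)C)[C@H](O[Si](C)(C)C(C)(C)C)C/C(C)=C/CC1 | intermediate
24 | tertiary alcohol (4R; C4 methyl and OH, C4–OH anti to C5–OPMB) | C[C@]1(O)[C@@H](OCc2ccc(OC)cc2)[C@@H](OCc3ccc4ccccc4c3)[C@H](C(C)C)[C@H](O[Si](C)(C)C(C)(C)C)C/C(C)=C/CC1 | intermediate
25 | 4,5-diol (C5–OH free) | C[C@]1(O)[C@@H](O)[C@@H](OCc2ccc3ccccc3c2)[C@H](C(C)C)[C@H](O[Si](C)(C)C(C)(C)C)C/C(C)=C/CC1 | intermediate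
26 | C5 mesylate of 25 | C[C@]1(O)[C@@H](OS(C)(=O)=O)[C@@H](OCc2ccc3ccccc3c2)[C@H](C(C)C)[C@H](O[Si](C)(C)C(C)(C)C)C/C(C)=C/CC1 | intermediate
27 | trans-4,5-epoxide (4R,5R,6S,7S,8R; 6-ONAP, 8-OTBS) | C[C@]12O[C@@H]1[C@@H](OCc3ccc4ccccc4c3)[C@H](C(C)C)[C@H](O[Si](C)(C)C(C)(C)C)C/C(C)=C/CC2 | intermediate
28 | epoxy alcohol (4R,5R,6S,7S,8R; 6-OH, 8-OTBS) | C[C@]12O[C@@H]1[C@@H](O)[C@H](C(C)C)[C@H](O[Si](C)(C)C(C)(C)C)C/C(C)=C/CC2 | intermediate
29 | vanillic acid | COc1cc(C(=O)O)ccc1O | starting material
30 | tert-butyldimethylsilyl 4-(tert-butyldimethylsilyloxy)-3-methoxybenzoate | COc1cc(C(=O)O[Si](C)(C)C(C)(C)C)ccc1O[Si](C)(C)C(C)(C)C | intermediate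
31 | 4-(tert-butyldimethylsilyloxy)-3-methoxybenzoic acid | COc1cc(C(=O)O)ccc1O[Si](C)(C)C(C)(C)C | intermediate
32 | mixed anhydride of 31 with 2,4,6-trichlorobenzoic acid | COc1cc(C(=O)OC(=O)c2c(Cl)cc(Cl)cc2Cl)ccc1O[Si](C)(C)C(C)(C)C | intermediate
33 | bis-TBS-protected target (C6 4-silyloxy-3-methoxybenzoate, 8-OTBS) | COc1cc(C(=O)O[C@H]2[C@H](C(C)C)[C@H](O[Si](C)(C)C(C)(C)C)C/C(C)=C/CC[C@@]3(C)O[C@H]23)ccc1O[Si](C)(C)C(C)(C)C | intermediate
34 | target, (4R,5R,6S,7R,8R,1(10)E)-4,5-epoxy-8-hydroxy-7-isopropyl-4,10-dimethylcyclodec-1(10)-en-6-yl 4-hydroxy-3-methoxybenzoate (ring locants of the target) | COc1cc(C(=O)O[C@H]2[C@H](C(C)C)[C@H](O)C/C(C)=C/CC[C@@]3(C)O[C@H]23)ccc1O | target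

**Step count and risks**

Total step count: 22. Longest linear sequence: 21 steps (steps 1–19, 21, 22, from diethyl L-tartrate); step 20 is a one-step side branch.

Steps most likely to fail:

1. Step 15 (Proposed new method). The tethered allylpalladium/enolate pair may not recombine within the ring: intermolecular allylation to oligomers, or protonation of the enolate with loss of the allyl unit as a diene by β-hydride elimination, could prevail. The fallback sets out from aldehyde 17. Roskamp homologation with methyl diazoacetate (SnCl2 cat.) would give methyl β-keto ester F1, and methyl chloroformate/pyridine would convert its allylic alcohol into allylic methyl carbonate F2. Intramolecular Tsuji–Trost alkylation of the stabilised β-keto ester anion (Pd(PPh3)4, dppe, THF, high dilution, reflux) would close the ten-membered ring as cyclic β-keto ester F3. Krapcho demethoxycarbonylation (LiCl, wet DMSO, 120 °C) would then return to ketone 23.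

2. Step 14. The acylketene may dimerise or be trapped intermolecularly before the 12-membered ring closes. The fallback sets out from allylic alcohol 15 and closes the ring through the C3–C4 bond instead. Acylation with bromoacetyl bromide/pyridine would give bromoacetate F4, and periodic acid would unmask aldehyde F5. A SmI2-mediated intramolecular Reformatsky reaction (THF, −78 °C, high dilution) would give β-hydroxy macrolactone F6, and Dess–Martin oxidation would return to macrolactone 20.

3. Step 16. Chelation control may be overridden by the ring conformation (poor or reversed facial selectivity), giving the C4 epimer and hence, after closure, the cis-oxirane. The fallback sets out from ketone 23 and uses that epimer, C4-epimeric tertiary alcohol F7. Ceric ammonium nitrate would give diol F8, and 1,1′-thiocarbonyldiimidazole would give cyclic thiocarbonate F9. Corey–Winter syn-elimination (1,3-dimethyl-2-phenyl-1,3,2-diazaphospholidine, 40 °C) would give stereospecifically (4E)-diene F10, and DDQ would free allylic alcohol F11. Hydroxyl-directed epoxidation (VO(acac)2, t-BuOOH) on the outer face of the ring, syn to C6–OH under A(1,3) control, would return to epoxy alcohol 28.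

**Further compounds**

F1 | step 15 | methyl β-keto ester (methyl analogue of 18) | COC(=O)CC(=O)[C@@H](OCc1ccc(OC)cc1)[C@@H](OCc2ccc3ccccc3c2)[C@H](C(C)C)[C@H](O[Si](C)(C)C(C)(C)C)C/C(C)=C/CO
F2 | step 15 | allylic methyl carbonate of F1 | COC(=O)CC(=O)[C@@H](OCc1ccc(OC)cc1)[C@@H](OCc2ccc3ccccc3c2)[C@H](C(C)C)[C@H](O[Si](C)(C)C(C)(C)C)C/C(C)=C/COC(=O)OC
F3 | step 15 | ten-membered cyclic β-keto ester (methyl ester on C3, C3 epimers) | O=C1[C@@H](OCc2ccc(OC)cc2)[C@@H](OCc3ccc4ccccc4c3)[C@H](C(C)C)[C@H](O[Si](C)(C)C(C)(C)C)C/C(C)=C/CC1C(=O)OC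
F4 | step 14 | bromoacetate of 15 | CC1(C)OC[C@H](O1)[C@@H](OCc2ccc(OC)cc2)[C@@H](OCc3ccc4ccccc4c3)[C@H](C(C)C)[C@H](O[Si](C)(C)C(C)(C)C)C/C(C)=C/COC(=O)CBr
F5 | step 14 | C4 aldehyde bromoacetate | O=C[C@@H](OCc1ccc(OC)cc1)[C@@H](OCc2ccc3ccccc3c2)[C@H](C(C)C)[C@H](O[Si](C)(C)C(C)(C)C)C/C(C)=C/COC(=O)CBr
F6 | step 14 | 12-membered β-hydroxy macrolactone (C4 epimers) | O=C1CC(O)[C@@H](OCc2ccc(OC)cc2)[C@@H](OCc3ccc4ccccc4c3)[C@H](C(C)C)[C@H](O[Si](C)(C)C(C)(C)C)C/C(C)=C/CO1
F7 | step 16 | C4-epimeric tertiary alcohol (4S; C4–OH syn to C5–OPMB) | C[C@@]1(O)[C@@H](OCc2ccc(OC)cc2)[C@@H](OCc3ccc4ccccc4c3)[C@H](C(C)C)[C@H](O[Si](C)(C)C(C)(C)C)C/C(C)=C/CC1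
F8 | step 16 | C4-epimeric 4,5-diol | C[C@@]1(O)[C@@H](O)[C@@H](OCc2ccc3ccccc3c2)[C@H](C(C)C)[C@H](O[Si](C)(C)C(C)(C)C)C/C(C)=C/CC1
F9 | step 16 | 4,5-cyclic thiocarbonate of F8 | C[C@@]12OC(=S)O[C@H]1[C@@H](OCc3ccc4ccccc4c3)[C@H](C(C)C)[C@H](O[Si](C)(C)C(C)(C)C)C/C(C)=C/CC2
F10 | step 16 | (1(10)E,4E)-diene (6-ONAP, 8-OTBS) | C/C1=C\[C@@H](OCc2ccc3ccccc3c2)[C@H](C(C)C)[C@H](O[Si](C)(C)C(C)(C)C)C/C(C)=C/CC1
F11 | step 16 | (1(10)E,4E)-dien-6-ol (8-OTBS) | C/C1=C\[C@@H](O)[C@H](C(C)C)[C@H](O[Si](C)(C)C(C)(C)C)C/C(C)=C/CC1
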